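The whole plan rests on the C1=C10 double bond of the cyclodecene ring (C1–C10, germacrane numbering), the ring-cis trisubstituted olefin that carries the C14 carboxyl. It is traced back to SO2 extrusion from an eleven-membered thiacycle with sulfur between C1 and C10. One Ramberg–Bäcklund operation forges the C1–C10 bond, fixes the olefin geometry and contracts the ring from eleven to ten atoms. The precursor is a macrocyclic sulfone, α-sulfonyl ester at C10 and propargylic at C1 (C2≡C3 alkyne), closed by double displacement of a bis-mesylate with sulfide. C7 and C8 come from one radical conjugate addition that relays two purchased stereocentres (C6, C9).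

Key step: step 13

Remark: germacrane numbering is used for all intermediates (ring C1–C10, lactone O6/C12/C11, methylene C13, carboxyl C14, methyl C15; TMSE = 2-(trimethylsilyl)ethyl). The C10 stereocentre of 7–18 is destroyed in step 13, so its configuration is of no consequence.

Step 1
Reactants: 1 D-isoascorbic acid (erythorbic acid)
Product: 2 5,6-O-isopropylidene-D-isoascorbic acid
Conditions: 2,2-dimethoxypropane, p-TsOH (cat.), acetone, rt
Reagents that add atoms: 2,2-dimethoxypropane COC(C)(C)OC
Why: Acid-catalysed transketalisation engages the only vicinal diol (O5/O6) as the terminal dioxolane and leaves both stereocentres untouched.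

Step 2
Reactants: 2 5,6-O-isopropylidene-D-isoascorbic acid
Product: 4 methyl (2R,3R)-3,4-O-isopropylidene-D-erythronate, via potassium erythronate 3 (not isolated)
Conditions: 30% H2O2, K2CO3, H2O, 0 °C to rt; evaporate; MeI, MeCN, reflux
Reagents that add atoms: hydrogen peroxide OO; iodomethane CI
Why: Alkaline peroxide cleavage of the ene-diol lactone (the classical ascorbate degradation) removes two carbons as oxalate, and the remaining C4 carboxylate is O-alkylated by SN2, both stereocentres being spectators.

Step 3
Reactants: 4 methyl 3,4-O-isopropylidene-D-erythronate; 5 2-(trimethylsilyl)ethanol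
Product: 6 TMSE 3,4-O-isopropylidene-D-erythronate
Conditions: 5 (3 equiv), Ti(Oi-Pr)4 (10 mol %), toluene, 90 °C, MeOH distilled off
Reagents that add atoms: none
Why: Titanate-catalysed transesterification is driven by removal of methanol and installs the fluoride-labile ester that has to survive base, acid and oxidants until the last step.

Step 4
Reactants: 6 TMSE 3,4-O-isopropylidene-D-erythronate
Product: 7 TMSE (2R,3R)-2-O-mesyl-3,4-O-isopropylidene-D-erythronate (C14–C10–C9–C8 unit)
Conditions: MsCl, Et3N, CH2Cl2, 0 °C
Reagents that add atoms: methanesulfonyl chloride CS(=O)(=O)Cl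
Why: Routine sulfonylation turns O10 into the leaving group for sulfur and at the same time deactivates C10–H towards hydrogen abstraction in step 6.

Step 5
Reactants: 8 (S)-5-(hydroxymethyl)furan-2(5H)-one
Product: 9 (S)-5-[(triethylsilyloxy)methyl]furan-2(5H)-one
Conditions: TESCl, imidazole, CH2Cl2, 0 °C
Reagents that add atoms: chlorotriethylsilane CC[Si](Cl)(CC)CC
Why: Routine silylation, with a primary TES ether chosen because it can later be oxidised directly to the aldehyde.

Step 6
Reactants: 9 (S)-5-[(triethylsilyloxy)methyl]furan-2(5H)-one; 7 TMSE 2-O-mesyl-3,4-O-isopropylidene-D-erythronate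
Product: 10 C7–C8 coupled trans-lactone (C6 CH2OTES; C7 trans-dioxolanyl C8/C9; C10 OMs; C14 TMSE ester)
Conditions: 7 (3 equiv, excess recovered), (n-Bu4N)4W10O32 (2 mol %), MeCN, 390 nm LED, 25 °C
Reagents that add atoms: none
Why: In this decatungstate-photocatalysed hydrogen-atom transfer/Giese addition the electrophilic excited polyoxometalate abstracts the most hydridic and least hindered C–H (dioxolane CH2 = C8; C9–H and C10–H are polarity-mismatched by the mesyloxy ester), and the nucleophilic α-oxy radical adds to the butenolide β-carbon C7 anti to the C6 side chain and through its own face anti to the C9 substituent (trans-dioxolane), so that C7 and C8 are both set by substrate control in one event.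

Step 7
Reactants: 10 C7–C8 coupled trans-lactone
Product: 11 C5 aldehyde
Conditions: (COCl)2, DMSO, CH2Cl2, −78 to −40 °C; Et3N, −78 to 0 °C
Reagents that add atoms: none
Why: Swern oxidation applied directly to a primary triethylsilyl ether (the chlorosulfonium ion cleaves the unhindered Si–O bond) gives the aldehyde in one operation, and the low temperature protects the epimerisable C6.

Step 8
Reactants: 11 C5 aldehyde
Product: 12 (Z)-vinyl iodide C5H=C4(I)CH3 (iodine cis to C6)
Conditions: EtPPh3I, n-BuLi, THF, rt; I2, −78 °C; NaHMDS, −20 °C; then 11, −78 °C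
Reagents that add atoms: ethyltriphenylphosphonium iodide CC[P+](c1ccccc1)(c1ccccc1)c1ccccc1.[I-]; iodine II
Why: The Stork–Zhao-type Wittig olefination with the α-iodoethylidene ylide is kinetically Z-selective and places iodine cis to C6, as the ring-cis C4=C5 bond requires.

Step 9
Reactants: 12 (Z)-vinyl iodide; 13 propargyl alcohol
Product: 14 (Z)-enynol C6–C5H=C4(CH3)–C3≡C2–C1H2OH
Conditions: PdCl2(PPh3)2 (5 mol %), CuI (10 mol %), Et3N, THF, rt
Reagents that add atoms: none
Why: Sonogashira coupling proceeds with retention of the vinyl iodide geometry and brings in C1–C3 in one step.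

Step 10
Reactants: 14 (Z)-enynol
Product: 15 C1/C10 bis-mesylate
Conditions: MsCl, Et3N, CH2Cl2, −20 °C, used crude
Reagents that add atoms: methanesulfonyl chloride CS(=O)(=O)Cl
Why: Routine sulfonylation of the only free hydroxyl gives the second electrophilic terminus.

Step 11
Reactants: 15 C1/C10 bis-mesylate
Product: 17 eleven-membered cyclic sulfide (S between C1 and C10), via sodium C1-thiolate 16 (not isolated)
Conditions: Na2S, DMF, 0 °C to rt, slow addition, final 1 mM
Reagents that add atoms: sodium sulfide [Na+].[Na+].[S-2]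
Why: In this double SN2 thioetherification sulfide attacks the primary propargylic mesylate first, and thiolate 16 then displaces the carbonyl-activated secondary mesylate at C10 with inversion under high dilution, the Z-enyne turning the two chain ends towards each other.

Step 12
Reactants: 17 eleven-membered cyclic sulfide
Product: 18 eleven-membered cyclic sulfone
Conditions: 30% H2O2, (NH4)6Mo7O24·4H2O (10 mol %), EtOH, 0 °C to rt
Reagents that add atoms: hydrogen peroxide OO
Why: Molybdate-catalysed peroxide oxidation is chemoselective for sulfur and leaves the deactivated enyne olefin, the ketal and both esters untouched.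

Step 13
Reactants: 18 eleven-membered cyclic sulfone
Product: 21 ten-membered dienyne ester (C1=C10 ring-cis and CIP E; C2≡C3; C4=C5 Z), via alpha-chloro sulfone 19 (not isolated), via episulfone 20 (not isolated)
Conditions: KOt-Bu (1.05 equiv), THF, −78 °C; NCS (1.05 equiv); KOt-Bu (1.5 equiv), −78 to 0 °C
Reagents that add atoms: none
Why: The first equivalent of base removes only the doubly activated C10–H (α to SO2 and to the C14 ester) and NCS chlorinates that carbon to 19; the second equivalent deprotonates the propargylic α′-carbon C1, the carbanion displaces chloride in a 1,3-elimination to episulfone 20, and cheletropic loss of SO2 leaves the C1=C10 double bond, so that the eleven-membered thiacycle contracts to the ten-membered carbocycle. This is the Ramberg–Bäcklund reaction, and the closest known case is the contraction of eleven-membered bis-propargylic α-chloro sulfones to ten-membered enediynes. The only ring closed directly is the transient thiirane 1,1-dioxide (3-exo-tet), and the carbocycle results from its collapse. No stereocentre is created; the stereo-element is the olefin geometry, and only an episulfone with C9 and C2 cis fits into a ring that also holds the linear C1–C2≡C3–C4 unit, which leads to the ring-cis olefin that is also the tiglate-type, thermodynamically preferred enoate. The step needs three selectivities. Halogenation must go to C10, which the large acidity gap between C10–H and C1–H secures. Chlorination must outrun E1cB loss of O9, which should hold because O9 is a tethered ketal alkoxide, the C10 anion exists only at −78 °C, and C10 is quaternary afterwards. Closure must outrun propargyl–allenyl isomerisation, which is favoured by the low temperature and by the carbonyl-activated C–Cl bond. C4=C5 is kept as an olefin and C2–C3 as an alkyne at this stage so that the C1 anion has no β- or vinylogous leaving group and the product cannot undergo 6π-electrocyclisation.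

Step 14
Reactants: 21 ten-membered dienyne ester
Product: 24 α-methylene lactone, via Mannich base 22 (not isolated), via methiodide 23 (not isolated)
Conditions: LDA, THF, −78 °C; CH2=NMe2+ I−, −78 °C to rt; MeI, CH2Cl2/MeOH, rt; aq. NaHCO3
Reagents that add atoms: Eschenmoser's salt C=[N+](C)C.[I-]
Why: In the Eschenmoser methylenation the lactone enolate (C11–H2 is the only acidic C–H left) is aminomethylated anti to the C7 substituent, and quaternisation with mild-base elimination unveils the exocyclic methylene and erases the transient C11 centre.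

Step 15
Reactants: 24 α-methylene lactone
Product: 25 8,9-diol
Conditions: AcOH/H2O 4:1, 50 °C
Reagents that add atoms: none
Why: Acid hydrolysis of the ketal is placed at a stage without any epoxide, and TMSE ester, lactone and dienyne tolerate aqueous acetic acid.

Step 16
Reactants: 25 8,9-diol
Product: 26 9-O-acetyl-8-ol
Conditions: Ac2O (1.05 equiv), pyridine, CH2Cl2, −40 °C
Reagents that add atoms: acetic anhydride CC(=O)OC(C)=O
Why: In this kinetically controlled mono-acylation the allylic, more acidic C9–OH, flanked by the planar sp2 C10, should react before the C8–OH, which is flanked by the branched, lactone-bearing C7.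

Step 17
Reactants: 27 angelic acid
Product: 28 (Z)-2-methylbut-2-en-1-ol
Conditions: LiAlH4, Et2O, 0 °C
Reagents that add atoms: none
Why: Hydride reduction of the acid at low temperature keeps the Z geometry.

Step 18
Reactants: 28 (Z)-2-methylbut-2-en-1-ol
Product: 29 [(2S,3R)-2,3-dimethyloxiran-2-yl]methanol
Conditions: Ti(Oi-Pr)4 (10 mol %), L-(+)-DET (12 mol %), t-BuOOH, 4 Å MS, CH2Cl2, −20 °C
Reagents that add atoms: tert-butyl hydroperoxide CC(C)(C)OO
Why: Sharpless asymmetric epoxidation with L-(+)-tartrate delivers oxygen to the face that gives the 2S series, so both side-chain stereocentres are set by the catalyst and the cis relation follows from the Z olefin.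

Step 19
Reactants: 29 [(2S,3R)-2,3-dimethyloxiran-2-yl]methanol
Product: 30 (2R,3R)-2,3-epoxy-2-methylbutanoic acid (epoxyangelic acid)
Conditions: RuCl3 (2 mol %), NaIO4, CCl4/MeCN/H2O, rt
Reagents that add atoms: sodium periodate [Na+].[O-]I(=O)(=O)=O
Why: Catalytic RuO4 oxidation takes 2,3-epoxy alcohols to glycidic acids without touching the oxirane (the C2 descriptor changes only through CIP priorities).

Step 20
Reactants: 26 9-O-acetyl-8-ol; 30 (2R,3R)-epoxyangelic acid
Product: 32 8-O-epoxyangeloyl-9-O-acetyl dienyne, via mixed anhydride 31 (not isolated)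
Conditions: 30, 2,4,6-Cl3C6H2COCl, Et3N, toluene, rt; then 26, DMAP, rt
Reagents that add atoms: none
Why: Yamaguchi esterification couples hindered partners, and the quaternary α-carbon of the acid excludes epimerisation or ketene formation.

Step 21
Reactants: 32 8-O-epoxyangeloyl-9-O-acetyl dienyne
Product: 33 C4–C5 cis-epoxide (C4/C5 configured as in 37)
Conditions: m-CPBA, CH2Cl2, 0 °C
Reagents that add atoms: m-chloroperbenzoic acid OOC(=O)c1cccc(Cl)c1
Why: Prilezhaev epoxidation picks the only electron-rich olefin (C1=C10, C11=C13 and the alkyne are deactivated), and A(1,3) strain with the cis alkynyl group keeps H6 turned inward so that C7 and the ring cover one face and the peracid adds to the open face, which gives the 5,6-threo epoxide of the target.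

Step 22
Reactants: 33 C4–C5 cis-epoxide
Product: 34 (2Z)-diene epoxide
Conditions: H2 (1 atm), Lindlar catalyst, quinoline, EtOAc, 0 °C, stopped after one equivalent
Reagents that add atoms: none
Why: Lindlar semi-hydrogenation adds hydrogen syn to give the Z olefin, the alkyne occupying the poisoned palladium surface in preference to the conjugated olefins, and the triene that could electrocyclise is never formed because C4–C5 is already an epoxide.

Step 23
Reactants: 34 (2Z)-diene epoxide
Product: 35 TMSE ester of the target (2,3:4,5-diepoxide)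
Conditions: (R,R)-Jacobsen Mn(salen)Cl (10 mol %), NMO, m-CPBA, CH2Cl2, −78 °C
Reagents that add atoms: m-chloroperbenzoic acid OOC(=O)c1cccc(Cl)c1
Why: Jacobsen–Katsuki epoxidation is suited to cis-disubstituted olefins conjugated to a π-system, so the (R,R)-catalyst should select C2=C3 and deliver oxygen to the face that gives the (2R,3R)-cis-epoxide, by analogy with its sense of induction on cyclic conjugated cis-olefins, the ring hindering the C–C rotation that would lead to a trans-epoxide.

Step 24
Reactants: 35 TMSE ester of the target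
Product: 37 target, via tetrabutylammonium carboxylate 36 (not isolated)
Conditions: TBAF, THF, 0 °C; cold dilute HCl to pH 4
Reagents that add atoms: none
Why: Fluoride attack on silicon triggers β-fragmentation of the TMSE ester to ethene and the carboxylate under conditions that the epoxides, the acetate, the glycidic ester and the α-methylene lactone tolerate.

Compound list
1 | D-isoascorbic acid | OC[C@@H](O)[C@H]1OC(=O)C(O)=C1O | starting material
2 | 5,6-O-isopropylidene-D-isoascorbic acid | CC1(C)OC[C@@H](O1)[C@H]2OC(=O)C(O)=C2O | intermediate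
3 | potassium 3,4-O-isopropylidene-D-erythronate | [K+].[O-]C(=O)[C@H](O)[C@H]1COC(C)(C)O1 | intermediate
4 | methyl (2R,3R)-3,4-O-isopropylidene-D-erythronate | COC(=O)[C@H](O)[C@H]1COC(C)(C)O1 | intermediate
5 | 2-(trimethylsilyl)ethanol | C[Si](C)(C)CCO | starting material
6 | TMSE 3,4-O-isopropylidene-D-erythronate | C[Si](C)(C)CCOC(=O)[C@H](O)[C@H]1COC(C)(C)O1 | intermediate
7 | TMSE (2R,3R)-2-O-mesyl-3,4-O-isopropylidene-D-erythronate | C[Si](C)(C)CCOC(=O)[C@H](OS(C)(=O)=O)[C@H]1COC(C)(C)O1 | intermediate
8 | (S)-5-(hydroxymethyl)furan-2(5H)-one | O=C1O[C@H](CO)C=C1 | starting material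
9 | (S)-5-[(triethylsilyloxy)methyl]furan-2(5H)-one | O=C1O[C@H](CO[Si](CC)(CC)CC)C=C1 | intermediate
10 | C7–C8 coupled trans-lactone | O=C1O[C@H](CO[Si](CC)(CC)CC)[C@H](C1)[C@@H]2OC(C)(C)O[C@H]2[C@@H](OS(C)(=O)=O)C(=O)OCC[Si](C)(C)C | intermediate
11 | C5 aldehyde | O=C1O[C@H](C=O)[C@H](C1)[C@@H]2OC(C)(C)O[C@H]2[C@@H](OS(C)(=O)=O)C(=O)OCC[Si](C)(C)C | intermediate
12 | (Z)-vinyl iodide | O=C1O[C@H](/C=C(/C)I)[C@H](C1)[C@@H]2OC(C)(C)O[C@H]2[C@@H](OS(C)(=O)=O)C(=O)OCC[Si](C)(C)C | intermediate
13 | propargyl alcohol | C#CCO | starting material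
14 | (Z)-enynol | O=C1O[C@H](/C=C(/C)C#CCO)[C@H](C1)[C@@H]2OC(C)(C)O[C@H]2[C@@H](OS(C)(=O)=O)C(=O)OCC[Si](C)(C)C | intermediate
15 | C1/C10 bis-mesylate | O=C1O[C@H](/C=C(/C)C#CCOS(C)(=O)=O)[C@H](C1)[C@@H]2OC(C)(C)O[C@H]2[C@@H](OS(C)(=O)=O)C(=O)OCC[Si](C)(C)C | intermediate
16 | sodium C1-thiolate | O=C1O[C@H](/C=C(/C)C#CC[S-])[C@H](C1)[C@@H]2OC(C)(C)O[C@H]2[C@@H](OS(C)(=O)=O)C(=O)OCC[Si](C)(C)C.[Na+] | intermediate
17 | eleven-membered cyclic sulfide | C1C#C/C(C)=C\[C@H]2OC(=O)C[C@@H]2[C@@H]3OC(C)(C)O[C@H]3[C@@H](C(=O)OCC[Si](C)(C)C)S1 | intermediate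
18 | eleven-membered cyclic sulfone | C1C#C/C(C)=C\[C@H]2OC(=O)C[C@@H]2[C@@H]3OC(C)(C)O[C@H]3[C@@H](C(=O)OCC[Si](C)(C)C)S1(=O)=O | intermediate
19 | α-chloro sulfone (C10 configuration not defined) | C1C#C/C(C)=C\[C@H]2OC(=O)C[C@@H]2[C@@H]3OC(C)(C)O[C@H]3C(Cl)(C(=O)OCC[Si](C)(C)C)S1(=O)=O | intermediate
20 | episulfone (C9 and C2 cis on the thiirane dioxide; absolute sense at C1/C10 not defined) | [C@@H]12OC(C)(C)O[C@H]1C4(C(=O)OCC[Si](C)(C)C)C(S4(=O)=O)C#C/C(C)=C\[C@H]3OC(=O)C[C@@H]32 | intermediate
21 | ten-membered dienyne ester | [C@@H]12OC(C)(C)O[C@H]1/C(C(=O)OCC[Si](C)(C)C)=C\C#C/C(C)=C\[C@H]3OC(=O)C[C@@H]32 | intermediate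
22 | Mannich base (C13 trans to C8 on the lactone) | [C@@H]12OC(C)(C)O[C@H]1/C(C(=O)OCC[Si](C)(C)C)=C\C#C/C(C)=C\[C@H]3OC(=O)[C@@H](CN(C)C)[C@@H]32 | intermediate
23 | methiodide of 22 | [C@@H]12OC(C)(C)O[C@H]1/C(C(=O)OCC[Si](C)(C)C)=C\C#C/C(C)=C\[C@H]3OC(=O)[C@@H](C[N+](C)(C)C)[C@@H]32.[I-] | intermediate
24 | α-methylene lactone | [C@@H]12OC(C)(C)O[C@H]1/C(C(=O)OCC[Si](C)(C)C)=C\C#C/C(C)=C\[C@H]3OC(=O)C(=C)[C@@H]32 | intermediate
25 | 8,9-diol | [C@@H]1(O)[C@@H](O)/C(C(=O)OCC[Si](C)(C)C)=C\C#C/C(C)=C\[C@H]2OC(=O)C(=C)[C@@H]21 | intermediate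
26 | 9-O-acetyl-8-ol | [C@@H]1(O)[C@@H](OC(C)=O)/C(C(=O)OCC[Si](C)(C)C)=C\C#C/C(C)=C\[C@H]2OC(=O)C(=C)[C@@H]21 | intermediate
27 | angelic acid | C/C=C(/C)C(=O)O | starting material
28 | (Z)-2-methylbut-2-en-1-ol | C/C=C(/C)CO | intermediate
29 | [(2S,3R)-2,3-dimethyloxiran-2-yl]methanol | OC[C@]1(C)O[C@@H]1C | intermediate
30 | (2R,3R)-2,3-epoxy-2-methylbutanoic acid | OC(=O)[C@]1(C)O[C@@H]1C | intermediate
31 | mixed 2,4,6-trichlorobenzoic anhydride of 30 | O=C(OC(=O)[C@]1(C)O[C@@H]1C)c1c(Cl)cc(Cl)cc1Cl | intermediate
32 | 8-O-epoxyangeloyl-9-O-acetyl dienyne | [C@@H]1(OC(=O)[C@]3(C)O[C@@H]3C)[C@@H](OC(C)=O)/C(C(=O)OCC[Si](C)(C)C)=C\C#C/C(C)=C\[C@H]2OC(=O)C(=C)[C@@H]21 | intermediate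
33 | C4–C5 cis-epoxide | [C@@H]1(OC(=O)[C@]3(C)O[C@@H]3C)[C@@H](OC(C)=O)/C(C(=O)OCC[Si](C)(C)C)=C\C#C[C@]4(C)O[C@@H]4[C@H]2OC(=O)C(=C)[C@@H]21 | intermediate
34 | (2Z)-diene epoxide | [C@@H]1(OC(=O)[C@]3(C)O[C@@H]3C)[C@@H](OC(C)=O)/C(C(=O)OCC[Si](C)(C)C)=C\C=C/[C@]4(C)O[C@@H]4[C@H]2OC(=O)C(=C)[C@@H]21 | intermediate
35 | TMSE ester of the target | [C@@H]1(OC(=O)[C@]3(C)O[C@@H]3C)[C@@H](OC(C)=O)/C(C(=O)OCC[Si](C)(C)C)=C\[C@H]5O[C@H]5[C@]4(C)O[C@@H]4[C@H]2OC(=O)C(=C)[C@@H]21 | intermediate
36 | tetrabutylammonium salt of the target | C=C1C(=O)O[C@H]2[C@H]1[C@H](OC(=O)[C@]1(C)O[C@@H]1C)[C@@H](OC(C)=O)/C(C(=O)[O-])=C\[C@H]1O[C@H]1[C@]1(C)O[C@H]21.CCCC[N+](CCCC)(CCCC)CCCC | intermediate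
37 | target | C=C1C(=O)O[C@H]2[C@H]1[C@H](OC(=O)[C@]1(C)O[C@@H]1C)[C@@H](OC(C)=O)/C(C(=O)O)=C\[C@H]1O[C@H]1[C@]1(C)O[C@H]21 | target

Total step count: 24. Longest linear sequence: 20 steps (1 → 7 → 10 → 21 → 37; steps 1–4, 6–16, 20–24).

Steps most likely to fail

Step 13 may fail through E1cB expulsion of O9 from the C10 carbanion before it is chlorinated, or through halogen scrambling between C10 and C1. The fallback moves the halogenation to the sulfide oxidation level. It sets out from sulfide 17, which is treated with NCS in CH2Cl2 at 0 °C. This chlorosulfonium, Pummerer-type α-chlorination goes to the ester-bearing carbon without a free carbanion and gives the α-chloro sulfide F1. m-CPBA (2 equiv, −20 °C) oxidises F1 at sulfur. The fallback comes back to the route at α-chloro sulfone 19, now isolated, and a single charge of KOt-Bu then only has to deprotonate C1 on the way to 21.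

Step 11 may fail through oligomerisation or base-induced elimination, because the ring has to close at the hindered secondary C10. The fallback changes the ring-closing bond and sets out from enynol 14.
- KSAc (DMF, rt) displaces the C10 mesylate intermolecularly with inversion to give the C10 thioacetate F2.
- An Appel reaction (CBr4, PPh3, CH2Cl2) converts the C1 hydroxyl into the propargylic bromide F3.
- K2CO3 in degassed MeOH/THF at high dilution frees the thiolate, which closes the ring at the unhindered primary C1.

The fallback comes back at 17 with the same C10 configuration.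

Step 16 may fail through poor site selectivity between the two secondary hydroxyls, or through acetyl migration from O9 to O8 during step 20. The fallback differentiates the two positions by oxidation level and sets out from diol 25.
- MnO2 (CH2Cl2, rt) oxidises only the allylic C9–OH to the C9 ketone F4.
- Mixed anhydride 31 with DMAP acylates the remaining C8–OH to the keto ester F5.
- Luche reduction (NaBH4, CeCl3·7H2O, MeOH, −78 °C) should give the 9α-alcohol F6, because polar Felkin–Anh attack anti to the C8–O bond leads to the threo relationship.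
- Acetylation (Ac2O, pyridine) brings the fallback back to the route at 32.

Further compounds
F1 | step 13 | α-chloro sulfide (C10 configuration not defined) | C1C#C/C(C)=C\[C@H]2OC(=O)C[C@@H]2[C@@H]3OC(C)(C)O[C@H]3C(Cl)(C(=O)OCC[Si](C)(C)C)S1
F2 | step 11 | C10 thioacetate with free C1 hydroxyl | O=C1O[C@H](/C=C(/C)C#CCO)[C@H](C1)[C@@H]2OC(C)(C)O[C@H]2[C@H](SC(C)=O)C(=O)OCC[Si](C)(C)C
F3 | step 11 | C10 thioacetate C1 propargylic bromide | O=C1O[C@H](/C=C(/C)C#CCBr)[C@H](C1)[C@@H]2OC(C)(C)O[C@H]2[C@H](SC(C)=O)C(=O)OCC[Si](C)(C)C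
F4 | step 16 | 8-hydroxy C9 ketone | [C@@H]1(O)C(=O)/C(C(=O)OCC[Si](C)(C)C)=C\C#C/C(C)=C\[C@H]2OC(=O)C(=C)[C@@H]21
F5 | step 16 | 8-O-epoxyangeloyl C9 ketone | [C@@H]1(OC(=O)[C@]3(C)O[C@@H]3C)C(=O)/C(C(=O)OCC[Si](C)(C)C)=C\C#C/C(C)=C\[C@H]2OC(=O)C(=C)[C@@H]21
F6 | step 16 | 8-O-epoxyangeloyl 9α-alcohol | [C@@H]1(OC(=O)[C@]3(C)O[C@@H]3C)[C@@H](O)/C(C(=O)OCC[Si](C)(C)C)=C\C#C/C(C)=C\[C@H]2OC(=O)C(=C)[C@@H]21
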